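**Retrosynthetic overview**

1. Position numbers follow the isochromene skeleton: C1 lactone carbonyl, O2, C3 (CH3), C4, C4a, C5 (quaternary, S), C6 ketone, C7 (CH3), C8 enol carbon, C8a.
2. Enabling feature: the carbocycle C5–C6–C7–C8–C8a–C4a is a cyclohexa-2,4-dienone whose sp3 carbon C5 sits next to the C6 carbonyl and carries no hydrogen, with oxygen on C6 and C8 (1,3) around C7–CH3. This is the product pattern of a dienylketene 6π-electrocyclization fed by a vinylketene and an alkynyl ether, and the missing hydrogen stops it before aromatisation.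
3. Disconnections: the pyranone ring (O2–C3 bond) by 6-endo lactonisation of a C1 tert-butyl ester onto a C4≡C3 propynyl group; the carbocycle by C5–C6 closure of a dienylketene made in situ from an α-diazo β-keto ester and (−)-menthyl propynyl ether; the diazo ester from farnesyl bromide, methyl propiolate, Me2CuLi, propyne and a malonate half-ester.
4. Ring order: carbocycle first (step 8), pyranone second (step 10); the menthyl group makes the two C5 epimers separable (step 9) and is removed last (step 11).

Key step: step 8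

Assumption: the 6π closure is taken to have no facial preference at C5, so the (S) configuration is obtained in step 9 by separating the two menthyl-tagged C5 epimers, and the geometry of the C4a=C5 alkene is therefore not stereochemically critical.

**Route**

Step 1
Reactants: 1 (2E,6E)-farnesyl bromide; 2 methyl propiolate
Product: 3 methyl (5E,9E)-6,10,14-trimethylpentadeca-5,9,13-trien-2-ynoate
Conditions: CuI (10 mol %), NaI (10 mol %), K2CO3, DMF, rt
Reagents that add atoms: none
Why: Copper-catalysed alkynylation of the primary allylic bromide by the terminal alkyne should take place at the unhindered CH2 terminus and leave the two E alkenes in place; no stereocenter is formed.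

Step 2
Reactants: 3
Product: 5 methyl (2E,5E,9E)-2-iodo-3,6,10,14-tetramethylpentadeca-2,5,9,13-tetraenoate, via lithium alkenyl(methyl)cuprate 4 (not isolated)
Conditions: Me2CuLi, THF, −78 °C; then I2, −78 °C to 0 °C
Reagents that add atoms: lithium dimethylcuprate, [Li+].C[Cu-]C; iodine, [I][I]
Why: Syn carbocupration of the ynoate puts the new methyl group and copper on the same side, and iodinolysis of the C–Cu bond with retention should give the E iodoalkene (methyl cis to iodine), a geometry that has no bearing on the final stereocenter.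

Step 3
Reactants: 5
Product: 6 methyl (2Z,5E,9E)-3,6,10,14-tetramethyl-2-(prop-1-yn-1-yl)pentadeca-2,5,9,13-tetraenoate
Conditions: propyne (1 atm), Pd(PPh3)2Cl2 (3 mol %), CuI (5 mol %), Et3N, THF, rt
Reagents that add atoms: propyne, CC#C
Why: Sonogashira coupling of an α-iodo enoate proceeds with retention of alkene geometry and installs the propynyl group that becomes C4, C3 and the C3 methyl group without touching the skipped triene.

Step 4
Reactants: 6
Product: 7 (2Z,5E,9E)-3,6,10,14-tetramethyl-2-(prop-1-yn-1-yl)pentadeca-2,5,9,13-tetraenoic acid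
Conditions: LiOH·H2O, THF/MeOH/H2O, 40 °C; then 1 M HCl
Reagents that add atoms: lithium hydroxide, [Li+].[OH-]
Why: Saponification (acyl substitution by hydroxide) is the only reaction open to 6 here, since there is no α-hydrogen and the β-carbon is fully substituted.

Step 5
Reactants: 7
Product: 9 tert-butyl (4Z,7E,11E)-5,8,12,16-tetramethyl-3-oxo-4-(prop-1-yn-1-yl)heptadeca-4,7,11,15-tetraenoate, via acyl imidazolide 8 (not isolated)
Conditions: 1,1'-carbonyldiimidazole, THF, rt; then KO2CCH2CO2tBu, MgCl2, Et3N, MeCN, rt; 1 M HCl work-up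
Reagents that add atoms: 1,1'-carbonyldiimidazole, O=C(n1ccnc1)n1ccnc1 (its atoms stay only in 8); potassium tert-butyl malonate, [K+].[O-]C(=O)CC(=O)OC(C)(C)C
Why: Activation as the acyl imidazolide, C-acylation of the malonate half-ester and decarboxylation on acidic work-up (Masamune–Brooks reaction) should give the β-keto ester under nearly neutral conditions that avoid γ-deprotonation of the enoyl unit.

Step 6
Reactants: 9
Product: 10 tert-butyl (4Z,7E,11E)-2-diazo-5,8,12,16-tetramethyl-3-oxo-4-(prop-1-yn-1-yl)heptadeca-4,7,11,15-tetraenoate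
Conditions: 4-acetamidobenzenesulfonyl azide, Et3N, MeCN, 0 °C to rt, dark
Reagents that add atoms: 4-acetamidobenzenesulfonyl azide, CC(=O)Nc1ccc(cc1)S(=O)(=O)N=[N+]=[N-]
Why: Regitz diazo transfer to the doubly activated methylene group is general for β-keto esters and gives the Wolff precursor without creating a stereocenter.

Step 7
Reactants: 11 (−)-menthol
Product: 14 (1R,2S,5R)-5-methyl-2-(propan-2-yl)cyclohexyl prop-1-yn-1-yl ether, via dichlorovinyl ether 12 (not isolated), via lithium alkynyl ether 13 (not isolated)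
Conditions: KH, THF, 0 °C; trichloroethylene, −50 °C to rt; n-BuLi (2.4 equiv), −78 °C; MeI, DMPU, −78 °C to rt
Reagents that add atoms: trichloroethylene, ClC=C(Cl)Cl; iodomethane, C[I]
Why: Addition–elimination of the potassium alkoxide on trichloroethylene, dehydrochlorination and chlorine–lithium exchange with n-BuLi, and C-methylation make up the established trichloroethylene route to alkynyl ethers; the C–O bond of menthol is never broken, so its three stereocenters are retained.

Step 8
Reactants: 10; 14 (3 equiv)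
Product: 18 tert-butyl (3RS)-3,5-dimethyl-6-{[(1R,2S,5R)-5-methyl-2-(propan-2-yl)cyclohexyl]oxy}-4-oxo-2-(prop-1-yn-1-yl)-3-[(2E,6E)-3,7,11-trimethyldodeca-2,6,10-trien-1-yl]cyclohexa-1,5-diene-1-carboxylate (pair of C3 epimers), via vinylketene 15 (not isolated), via alkenylcyclobutenone 16 (not isolated), via dienylketene 17 (not isolated)
Conditions: hν (254 nm, Vycor), ClCH2CH2Cl, rt; then 80 °C, dark
Reagents that add atoms: none
Why: Irradiation triggers a Wolff rearrangement of 10 (1,2-shift of the alkenyl group from C6 to C8a, loss of N2) to the ester-substituted vinylketene 15, and the nucleophilic methyl-bearing carbon of alkynyl ether 14 attacks the ketene carbon C6 so that a regioselective [2+2] cycloaddition closes the four-membered ring of 16 (C6–C7 and C8–C8a bonds; the C8a stereocenter of 16 is transient). Warming opens 16 by 4π conrotatory cleavage of C6–C8a to dienylketene 17, which closes the six-membered carbocycle by 6π disrotatory electrocyclization between the ketene carbon C6 and the fully substituted alkene carbon C5; as C5 carries no hydrogen the sequence stops at the cyclohexa-2,4-dienone. The closest known reaction type is the Danheiser benzannulation in its diazo ketone variant with alkynyl ethers, and the last event is the thermal reverse of the Barton–Quinkert photo-opening of 2,4-cyclohexadienones. The step needs periselectivity and regioselectivity in the ketene–alkyne union ([2+2] across the ketene C=C instead of a hetero-[4+2] through the ester carbonyl), which the strongly polarised O–C≡C–CH3 unit and the low heterodiene reactivity of an ester carbonyl compared with a ketone should secure, and it needs the alkenyl arm of 17 cis to the ketene arm, which the reversible ring opening supplies. C5 is the only lasting new stereocenter, and nothing in 17 is expected to control the face on which it forms (the menthyl group lies across the ring), so 18 should arise as both C5 epimers; the resident (1R,2S,5R)-menthyl group makes them diastereomers, and this is the element that secures the (S) configuration in step 9. No facial selectivity is therefore demanded of this step, and material of the unwanted configuration is not lost, because irradiation near 366 nm should re-open it to 17, which re-closes thermally to the epimer pair.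

Step 9
Reactants: 18
Product: 19 tert-butyl (3S)-3,5-dimethyl-6-{[(1R,2S,5R)-5-methyl-2-(propan-2-yl)cyclohexyl]oxy}-4-oxo-2-(prop-1-yn-1-yl)-3-[(2E,6E)-3,7,11-trimethyldodeca-2,6,10-trien-1-yl]cyclohexa-1,5-diene-1-carboxylate
Conditions: preparative normal-phase HPLC (silica, hexane/EtOAc), dark
Reagents that add atoms: none
Why: The covalently bound (1R,2S,5R)-menthyl group makes the two C3 epimers of 18 diastereomers, so that chromatography on an achiral phase (resolution through a covalent chiral auxiliary) should deliver the (3S) epimer, the fractions being assigned by comparing measured and calculated electronic circular dichroism; the quaternary carbon cannot epimerise in the dark.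

Step 10
Reactants: 19
Product: 20 (5S)-3,5,7-trimethyl-8-{[(1R,2S,5R)-5-methyl-2-(propan-2-yl)cyclohexyl]oxy}-5-[(2E,6E)-3,7,11-trimethyldodeca-2,6,10-trien-1-yl]-1H-isochromene-1,6(5H)-dione
Conditions: ZnBr2 (3 equiv), CH2Cl2, rt, dark
Reagents that add atoms: none
Why: ZnBr2 removes the tert-butyl group as 2-methylpropene and, as in the ZnBr2-catalysed lactonisation of (Z)-2-en-4-ynoic acids, directs the carboxyl oxygen to the methyl-bearing alkyne carbon (6-endo-dig), which forms the aromatic 2-pyranone ring; C5 is quaternary and is not affected.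

Step 11
Reactants: 20
Product: 21 (5S)-8-hydroxy-3,5,7-trimethyl-5-[(2E,6E)-3,7,11-trimethyldodeca-2,6,10-trien-1-yl]-1H-isochromene-1,6(5H)-dione (5-farnesyl-isochromene, target)
Conditions: 2 M HCl, THF, rt to 40 °C, dark
Reagents that add atoms: water, O
Why: Acid hydrolysis of the vinylogous ester (addition of water at C8, loss of menthol) frees the enolised 1,3-dione, which settles in the tautomer with the C8 hydroxyl hydrogen-bonded to the lactone carbonyl; the quaternary C5 cannot epimerise by enolisation.

**Compound list**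

1 | (2E,6E)-farnesyl bromide, (2E,6E)-1-bromo-3,7,11-trimethyldodeca-2,6,10-triene | CC(C)=CCC/C(C)=C/CC/C(C)=C/CBr | starting material
2 | methyl propiolate (methyl prop-2-ynoate) | C#CC(=O)OC | starting material
3 | methyl (5E,9E)-6,10,14-trimethylpentadeca-5,9,13-trien-2-ynoate | CC(C)=CCC/C(C)=C/CC/C(C)=C/CC#CC(=O)OC | intermediate
4 | lithium alkenyl(methyl)cuprate from syn addition of Me2CuLi to 3 (copper on C2, cis to the new C3 methyl group) | CC(C)=CCC/C(C)=C/CC/C(C)=C/C/C(C)=C(/[Cu-]C)C(=O)OC.[Li+] | intermediate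
5 | methyl (2E,5E,9E)-2-iodo-3,6,10,14-tetramethylpentadeca-2,5,9,13-tetraenoate | CC(C)=CCC/C(C)=C/CC/C(C)=C/C/C(C)=C(/I)C(=O)OC | intermediate
6 | methyl (2Z,5E,9E)-3,6,10,14-tetramethyl-2-(prop-1-yn-1-yl)pentadeca-2,5,9,13-tetraenoate | CC(C)=CCC/C(C)=C/CC/C(C)=C/C/C(C)=C(/C#CC)C(=O)OC | intermediate
7 | (2Z,5E,9E)-3,6,10,14-tetramethyl-2-(prop-1-yn-1-yl)pentadeca-2,5,9,13-tetraenoic acid | CC(C)=CCC/C(C)=C/CC/C(C)=C/C/C(C)=C(/C#CC)C(=O)O | intermediate
8 | 1-[(2Z,5E,9E)-3,6,10,14-tetramethyl-2-(prop-1-yn-1-yl)pentadeca-2,5,9,13-tetraenoyl]imidazole | CC(C)=CCC/C(C)=C/CC/C(C)=C/C/C(C)=C(/C#CC)C(=O)n1ccnc1 | intermediate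
9 | tert-butyl (4Z,7E,11E)-5,8,12,16-tetramethyl-3-oxo-4-(prop-1-yn-1-yl)heptadeca-4,7,11,15-tetraenoate | CC(C)=CCC/C(C)=C/CC/C(C)=C/C/C(C)=C(/C#CC)C(=O)CC(=O)OC(C)(C)C | intermediate
10 | tert-butyl (4Z,7E,11E)-2-diazo-5,8,12,16-tetramethyl-3-oxo-4-(prop-1-yn-1-yl)heptadeca-4,7,11,15-tetraenoate | CC(C)=CCC/C(C)=C/CC/C(C)=C/C/C(C)=C(/C#CC)C(=O)C(=[N+]=[N-])C(=O)OC(C)(C)C | intermediate
11 | (−)-menthol, (1R,2S,5R)-5-methyl-2-(propan-2-yl)cyclohexan-1-ol | O[C@@H]1C[C@H](C)CC[C@H]1C(C)C | starting material
12 | (1R,2S,5R)-5-methyl-2-(propan-2-yl)cyclohexyl (E)-1,2-dichloroethenyl ether | Cl/C=C(/Cl)O[C@@H]1C[C@H](C)CC[C@H]1C(C)C | intermediate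
13 | lithium 2-{[(1R,2S,5R)-5-methyl-2-(propan-2-yl)cyclohexyl]oxy}ethynide | [Li]C#CO[C@@H]1C[C@H](C)CC[C@H]1C(C)C | intermediate
14 | (1R,2S,5R)-5-methyl-2-(propan-2-yl)cyclohexyl prop-1-yn-1-yl ether | CC#CO[C@@H]1C[C@H](C)CC[C@H]1C(C)C | intermediate
15 | vinylketene: tert-butyl (3Z,6E,10E)-4,7,11,15-tetramethyl-2-(oxomethylidene)-3-(prop-1-yn-1-yl)hexadeca-3,6,10,14-tetraenoate (farnesyl CH2 cis to the ketene-bearing carbon) | CC(C)=CCC/C(C)=C/CC/C(C)=C/C/C(C)=C(/C#CC)C(=C=O)C(=O)OC(C)(C)C | intermediate
16 | alkenylcyclobutenone: tert-butyl 3-methyl-2-(menthyloxy)-4-oxocyclobut-2-ene-1-carboxylate carrying the 1-(prop-1-ynyl)-2,5,9,13-tetramethyltetradeca-1,4,8,12-tetraenyl group on ring C1 (both configurations at ring C1) | CC(C)=CCC/C(C)=C/CC/C(C)=C/C/C(C)=C(/C#CC)C1(C(=O)OC(C)(C)C)C(=O)C(C)=C1O[C@@H]2C[C@H](C)CC[C@H]2C(C)C | intermediate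
17 | dienylketene: O=C6=C7(CH3)–C8(O-menthyl)=C8a(CO2tBu)–C4a(propynyl)=C5(CH3)(CH2-farnesyl remainder), ketene arm and alkenyl arm cis on C8=C8a | CC(C)=CCC/C(C)=C/CC/C(C)=C/C/C(C)=C(/C#CC)\C(C(=O)OC(C)(C)C)=C(O[C@@H]1C[C@H](C)CC[C@H]1C(C)C)/C(C)=C=O | intermediate
18 | tert-butyl (3RS)-3,5-dimethyl-6-{[(1R,2S,5R)-5-methyl-2-(propan-2-yl)cyclohexyl]oxy}-4-oxo-2-(prop-1-yn-1-yl)-3-[(2E,6E)-3,7,11-trimethyldodeca-2,6,10-trien-1-yl]cyclohexa-1,5-diene-1-carboxylate (pair of C3 epimers; the quaternary ring carbon is drawn without configuration) | CC(C)=CCC/C(C)=C/CC/C(C)=C/CC1(C)C(=O)C(C)=C(O[C@@H]2C[C@H](C)CC[C@H]2C(C)C)C(C(=O)OC(C)(C)C)=C1C#CC | intermediate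
19 | tert-butyl (3S)-3,5-dimethyl-6-{[(1R,2S,5R)-5-methyl-2-(propan-2-yl)cyclohexyl]oxy}-4-oxo-2-(prop-1-yn-1-yl)-3-[(2E,6E)-3,7,11-trimethyldodeca-2,6,10-trien-1-yl]cyclohexa-1,5-diene-1-carboxylate | CC(C)=CCC/C(C)=C/CC/C(C)=C/C[C@]1(C)C(=O)C(C)=C(O[C@@H]2C[C@H](C)CC[C@H]2C(C)C)C(C(=O)OC(C)(C)C)=C1C#CC | intermediate
20 | (5S)-3,5,7-trimethyl-8-{[(1R,2S,5R)-5-methyl-2-(propan-2-yl)cyclohexyl]oxy}-5-[(2E,6E)-3,7,11-trimethyldodeca-2,6,10-trien-1-yl]-1H-isochromene-1,6(5H)-dione | CC(C)=CCC/C(C)=C/CC/C(C)=C/C[C@]1(C)C(=O)C(C)=C(O[C@@H]2C[C@H](C)CC[C@H]2C(C)C)c3c1cc(C)oc3=O | intermediate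
21 | (5S)-8-hydroxy-3,5,7-trimethyl-5-[(2E,6E)-3,7,11-trimethyldodeca-2,6,10-trien-1-yl]-1H-isochromene-1,6(5H)-dione | CC(C)=CCC/C(C)=C/CC/C(C)=C/C[C@]1(C)C(=O)C(C)=C(O)c2c1cc(C)oc2=O | target

**Step count and risks**

Total step count: 11. Longest linear sequence: 10 steps (steps 1 to 6, then 8 to 11; step 7 is the side branch).

Steps most likely to fail, each with a fallback:

Step 9. The two C3 epimers of 18 may co-elute, because the menthyl stereocenters lie across the ring from the quaternary carbon (a failure of diastereomer discrimination, not of reactivity). The fallback sets out from 18, taken on as the unseparated epimer pair. It is carried through the conditions of steps 10 and 11, so that 20 is formed together with its C5 epimer F1, and the hydrolysis then gives 21 together with its enantiomer F2. Compound 21 is separated from the enantiomer F2 by preparative chromatography on a chiral stationary phase (amylose tris(3,5-dimethylphenylcarbamate)), and the fallback comes back to the route at 21.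

Step 10. The carboxyl oxygen may close on the inner alkyne carbon (5-exo-dig) to give an alkylidenebutenolide, or the Lewis acid may start cation–olefin reactions of the triene chain. The fallback sets out from 19 and uses an electrophile-triggered closure instead. Iodocyclisation (I2, NaHCO3, MeCN, rt; 6-endo iodolactonisation with loss of the tert-butyl group) should give the 4-iodopyranone F3. Hydrodeiodination catalysed by zerovalent palladium (Pd(PPh3)4, Bu3SnH, THF, rt) then returns to the route at 20.

Step 11. Hydrolysis may stall at the hindered C8 centre, or the acid may open the enol lactone or protonate the trisubstituted alkenes before the ether is cleaved. The fallback sets out from 19, before the base-sensitive lactone exists. The vinylogous ester is cleaved by conjugate addition–elimination of hydroxide at C8 (KOH, MeOH/H2O, 50 °C; then dilute HCl) to give the free enol tert-butyl ester F4. The ZnBr2 lactonisation of step 10 is then run on F4, which comes back to the route at 21.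

Further compounds
F1 | step 9 | (5R)-3,5,7-trimethyl-8-{[(1R,2S,5R)-5-methyl-2-(propan-2-yl)cyclohexyl]oxy}-5-[(2E,6E)-3,7,11-trimethyldodeca-2,6,10-trien-1-yl]-1H-isochromene-1,6(5H)-dione (C5 epimer of 20) | CC(C)=CCC/C(C)=C/CC/C(C)=C/C[C@@]1(C)C(=O)C(C)=C(O[C@@H]2C[C@H](C)CC[C@H]2C(C)C)c3c1cc(C)oc3=O
F2 | step 9 | (5R)-8-hydroxy-3,5,7-trimethyl-5-[(2E,6E)-3,7,11-trimethyldodeca-2,6,10-trien-1-yl]-1H-isochromene-1,6(5H)-dione (enantiomer of 21) | CC(C)=CCC/C(C)=C/CC/C(C)=C/C[C@@]1(C)C(=O)C(C)=C(O)c2c1cc(C)oc2=O
F3 | step 10 | (5S)-4-iodo-3,5,7-trimethyl-8-{[(1R,2S,5R)-5-methyl-2-(propan-2-yl)cyclohexyl]oxy}-5-[(2E,6E)-3,7,11-trimethyldodeca-2,6,10-trien-1-yl]-1H-isochromene-1,6(5H)-dione | CC(C)=CCC/C(C)=C/CC/C(C)=C/C[C@]1(C)C(=O)C(C)=C(O[C@@H]2C[C@H](C)CC[C@H]2C(C)C)c3c1c(I)c(C)oc3=O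
F4 | step 11 | tert-butyl (3S)-6-hydroxy-3,5-dimethyl-4-oxo-2-(prop-1-yn-1-yl)-3-[(2E,6E)-3,7,11-trimethyldodeca-2,6,10-trien-1-yl]cyclohexa-1,5-diene-1-carboxylate | CC(C)=CCC/C(C)=C/CC/C(C)=C/C[C@]1(C)C(=O)C(C)=C(O)C(C(=O)OC(C)(C)C)=C1C#CC
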